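**Retrosynthetic overview**
- The C3 stereocentre is set last on the full skeleton: target ⇐ desilylation ⇐ oxidation of a cis-(3R,4R)-isoflavan-4-ol ⇐ Ru-catalysed transfer hydrogenation with dynamic kinetic resolution of an achiral isoflavone.
- Isoflavone ⇐ Suzuki–Miyaura coupling of a 3-iodochromone (rings A and C, prenyl already in place) with a 2,2-dimethylchroman-6-yl boronate (ring B with its pyran ring).
- Iodochromone ⇐ resorcinol: Nencki acylation, tert-propargyl ether, semi-hydrogenation/Claisen shift (C-prenyl between the two oxygens), silylation, enaminone/iodocyclisation (ring C closed here).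
- Boronate ⇐ 4-bromophenol and the same tert-propargyl chloride: thermal chromene formation (pyran ring of ring B), borylation, hydrogenation.
- Ring order: pyran ring on ring B and pyranone ring C on ring A in parallel, then the C3–aryl bond, then the stereocentre.

Assumption: operations run through in one flask or without purification (steps 4, 6, 8, 12) count as one step each; acetic acid, DMF-DMA, B2pin2 and the silyl chloride are treated as reagents.

**Step 1**
Reactants: 1 2-methylbut-3-yn-2-ol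
Product: 2 3-chloro-3-methylbut-1-yne
Conditions: conc. HCl, CaCl2, CuCl (cat.), Cu powder, 0 °C to rt
Reagents that add atoms: hydrogen chloride, Cl
Why: SN1 substitution of a tertiary propargylic alcohol through the stabilised propargyl cation, with CuCl suppressing allene formation.

**Step 2**
Reactants: 3 resorcinol
Product: 4 1-(2,4-dihydroxyphenyl)ethanone
Conditions: AcOH, ZnCl2, 140 °C
Reagents that add atoms: acetic acid, CC(=O)O
Why: Nencki (Friedel–Crafts) acylation of resorcinol occurs at C4, para to one hydroxyl and ortho to the other.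

**Step 3**
Reactants: 4 1-(2,4-dihydroxyphenyl)ethanone; 2 3-chloro-3-methylbut-1-yne
Product: 5 1-[2-hydroxy-4-(2-methylbut-3-yn-2-yloxy)phenyl]ethanone
Conditions: DBU, CuCl2·2H2O (cat.), MeCN, 0 °C to rt
Reagents that add atoms: none
Why: Copper-catalysed O-propargylation of the more acidic 4-OH, the 2-OH being tied up in the hydrogen bond to the ketone.

**Step 4**
Reactants: 5 1-[2-hydroxy-4-(2-methylbut-3-yn-2-yloxy)phenyl]ethanone
Product: 7 1-[2,4-dihydroxy-3-(3-methylbut-2-en-1-yl)phenyl]ethanone, via tert-allyl ether 6 (not isolated)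
Conditions: H2 (1 atm), Pd/CaCO3 poisoned with Pb(OAc)2, quinoline, o-xylene, rt; filter through Celite; then 140 °C, 3 h
Reagents that add atoms: none
Why: Lindlar semi-hydrogenation gives the 1,1-dimethylallyl ether, whose aromatic Claisen [3,3] rearrangement inverts the allyl unit to prenyl and goes to C3 because the chelated 2-hydroxyacetophenone fixes C3–C4 double-bond character.

**Step 5**
Reactants: 7 1-[2,4-dihydroxy-3-(3-methylbut-2-en-1-yl)phenyl]ethanone
Product: 8 1-[2-hydroxy-3-(3-methylbut-2-en-1-yl)-4-(triisopropylsilyloxy)phenyl]ethanone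
Conditions: TIPSCl, imidazole, DMAP (cat.), DMF, rt
Reagents that add atoms: triisopropylsilyl chloride, CC(C)[Si](Cl)(C(C)C)C(C)C
Why: Selective silylation of the free 4-OH, since the chelated 2-OH is far less nucleophilic; the silyl ether can later be removed with buffered fluoride without touching the stereocentre or the prenyl group.

**Step 6**
Reactants: 8 1-[2-hydroxy-3-(3-methylbut-2-en-1-yl)-4-(triisopropylsilyloxy)phenyl]ethanone
Product: 10 3-iodo-8-(3-methylbut-2-en-1-yl)-7-(triisopropylsilyloxy)-4H-chromen-4-one, via enaminone 9 (not isolated)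
Conditions: DMF-DMA, toluene, 80 °C; evaporate; then I2 (1.1 equiv), CHCl3, rt, dark
Reagents that add atoms: N,N-dimethylformamide dimethyl acetal, COC(OC)N(C)C; iodine, II
Why: Enaminone condensation followed by iodine-triggered cyclisation with loss of dimethylamine (Gammill 3-iodochromone synthesis); the very electron-rich enaminone takes up iodine much faster than the prenyl alkene.

**Step 7**
Reactants: 11 4-bromophenol; 2 3-chloro-3-methylbut-1-yne
Product: 12 1-bromo-4-(2-methylbut-3-yn-2-yloxy)benzene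
Conditions: DBU, CuCl2·2H2O (cat.), MeCN, 0 °C to rt
Reagents that add atoms: none
Why: The same copper-catalysed O-propargylation, which works well for hindered tertiary propargyl chlorides and electron-poor phenols.

**Step 8**
Reactants: 12 1-bromo-4-(2-methylbut-3-yn-2-yloxy)benzene
Product: 14 6-bromo-2,2-dimethyl-2H-chromene, via allenylphenol 13 (not isolated)
Conditions: PhNEt2, 190 °C, 3 h
Reagents that add atoms: none
Why: Propargyl Claisen rearrangement to the ortho-allenylphenol, then 1,5-hydrogen shift and oxa-6π electrocyclisation close the 2,2-dimethylpyran ring with bromine para to oxygen.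

**Step 9**
Reactants: 14 6-bromo-2,2-dimethyl-2H-chromene
Product: 15 2-(2,2-dimethyl-2H-chromen-6-yl)-4,4,5,5-tetramethyl-1,3,2-dioxaborolane
Conditions: B2pin2, Pd(dppf)Cl2 (3 mol%), KOAc, 1,4-dioxane, 85 °C
Reagents that add atoms: bis(pinacolato)diboron, CC1(C)OB(OC1(C)C)B1OC(C)(C)C(C)(C)O1
Why: Miyaura borylation of the aryl bromide; the weak base KOAc prevents homocoupling and the chromene alkene is inert.

**Step 10**
Reactants: 15 2-(2,2-dimethyl-2H-chromen-6-yl)-4,4,5,5-tetramethyl-1,3,2-dioxaborolane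
Product: 16 2-(2,2-dimethyl-3,4-dihydro-2H-chromen-6-yl)-4,4,5,5-tetramethyl-1,3,2-dioxaborolane
Conditions: H2 (1 atm), Pd/C (10%), EtOAc, rt
Reagents that add atoms: none
Why: Catalytic hydrogenation of the styrene-type C3–C4 double bond; doing it after borylation means no aryl halide is exposed to hydrogenolysis.

**Step 11**
Reactants: 10 3-iodo-8-(3-methylbut-2-en-1-yl)-7-(triisopropylsilyloxy)-4H-chromen-4-one; 16 2-(2,2-dimethyl-3,4-dihydro-2H-chromen-6-yl)-4,4,5,5-tetramethyl-1,3,2-dioxaborolane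
Product: 17 3-(2,2-dimethyl-3,4-dihydro-2H-chromen-6-yl)-8-(3-methylbut-2-en-1-yl)-7-(triisopropylsilyloxy)-4H-chromen-4-one
Conditions: Pd(dppf)Cl2 (5 mol%), Na2CO3 (2 M aq.), DME, 65 °C
Reagents that add atoms: none
Why: Suzuki–Miyaura coupling of the activated vinylic C–I bond with the aryl boronate joins the two halves as the isoflavone; mild carbonate spares the chromone ring and the hindered silyl ether.

**Step 12**
Reactants: 17 3-(2,2-dimethyl-3,4-dihydro-2H-chromen-6-yl)-8-(3-methylbut-2-en-1-yl)-7-(triisopropylsilyloxy)-4H-chromen-4-one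
Product: 19 (3R,4R)-3-(2,2-dimethyl-3,4-dihydro-2H-chromen-6-yl)-8-(3-methylbut-2-en-1-yl)-7-(triisopropylsilyloxy)-3,4-dihydro-2H-chromen-4-ol, via racemic isoflavanone 18 (not isolated)
Conditions: RuCl(p-cymene)[(R,R)-TsDPEN] (3 mol%), HCO2H/Et3N (2:3), EtOAc, 45 °C
Reagents that add atoms: none
Why: Noyori–Ikariya asymmetric transfer hydrogenation first reduces the enone C=C to the isoflavanone, which racemises by enolisation under Et3N while the (R,R)-catalyst reduces one enantiomer to the 4R alcohol with hydride delivered anti to the 3-aryl group, so dynamic kinetic resolution gives the cis-(3R,4R) alcohol and leaves the isolated prenyl alkene untouched.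

**Step 13**
Reactants: 19 (3R,4R)-3-(2,2-dimethyl-3,4-dihydro-2H-chromen-6-yl)-8-(3-methylbut-2-en-1-yl)-7-(triisopropylsilyloxy)-3,4-dihydro-2H-chromen-4-ol
Product: 20 (3R)-3-(2,2-dimethyl-3,4-dihydro-2H-chromen-6-yl)-8-(3-methylbut-2-en-1-yl)-7-(triisopropylsilyloxy)-2,3-dihydro-4H-chromen-4-one
Conditions: Dess–Martin periodinane (1.3 equiv), CH2Cl2, 0 °C to rt, 30 min; Na2S2O3/pH 7 buffer work-up
Reagents that add atoms: none
Why: Dess–Martin oxidation of the benzylic alcohol under non-basic conditions removes the C4 stereocentre and keeps the enolisable 3R centre intact.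

**Step 14**
Reactants: 20 (3R)-3-(2,2-dimethyl-3,4-dihydro-2H-chromen-6-yl)-8-(3-methylbut-2-en-1-yl)-7-(triisopropylsilyloxy)-2,3-dihydro-4H-chromen-4-one
Product: 21 (3R)-3-(2,2-dimethyl-3,4-dihydro-2H-chromen-6-yl)-7-hydroxy-8-(3-methylbut-2-en-1-yl)-2,3-dihydro-4H-chromen-4-one
Conditions: Bu4NF (1.1 equiv) premixed with AcOH (1.5 equiv), THF, 0 °C, 15 min; pH 7 buffer work-up
Reagents that add atoms: none
Why: Fluoride-mediated cleavage of the aryl silyl ether, buffered with acetic acid so that no free phenoxide or fluoride base enolises C3 and no strong acid cyclises the ortho-prenylphenol.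

**Compound list**
1 | 2-methylbut-3-yn-2-ol | CC(C)(O)C#C | starting material
2 | 3-chloro-3-methylbut-1-yne | CC(C)(Cl)C#C | intermediate
3 | resorcinol | Oc1cccc(O)c1 | starting material
4 | 1-(2,4-dihydroxyphenyl)ethanone | CC(=O)c1ccc(O)cc1O | intermediate
5 | 1-[2-hydroxy-4-(2-methylbut-3-yn-2-yloxy)phenyl]ethanone | CC(=O)c1ccc(OC(C)(C)C#C)cc1O | intermediate
6 | 1-[2-hydroxy-4-(2-methylbut-3-en-2-yloxy)phenyl]ethanone | CC(=O)c1ccc(OC(C)(C)C=C)cc1O | intermediate
7 | 1-[2,4-dihydroxy-3-(3-methylbut-2-en-1-yl)phenyl]ethanone | CC(=O)c1ccc(O)c(CC=C(C)C)c1O | intermediate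
8 | 1-[2-hydroxy-3-(3-methylbut-2-en-1-yl)-4-(triisopropylsilyloxy)phenyl]ethanone | CC(=O)c1ccc(O[Si](C(C)C)(C(C)C)C(C)C)c(CC=C(C)C)c1O | intermediate
9 | (E)-3-(dimethylamino)-1-[2-hydroxy-3-(3-methylbut-2-en-1-yl)-4-(triisopropylsilyloxy)phenyl]prop-2-en-1-one | CN(C)/C=C/C(=O)c1ccc(O[Si](C(C)C)(C(C)C)C(C)C)c(CC=C(C)C)c1O | intermediate
10 | 3-iodo-8-(3-methylbut-2-en-1-yl)-7-(triisopropylsilyloxy)-4H-chromen-4-one | CC(C)=CCc1c(O[Si](C(C)C)(C(C)C)C(C)C)ccc2c1OC=C(I)C2=O | intermediate
11 | 4-bromophenol | Oc1ccc(Br)cc1 | starting material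
12 | 1-bromo-4-(2-methylbut-3-yn-2-yloxy)benzene | C#CC(C)(C)Oc1ccc(Br)cc1 | intermediate
13 | 4-bromo-2-(3-methylbuta-1,2-dien-1-yl)phenol | CC(C)=C=Cc1cc(Br)ccc1O | intermediate
14 | 6-bromo-2,2-dimethyl-2H-chromene | CC1(C)C=Cc2cc(Br)ccc2O1 | intermediate
15 | 2-(2,2-dimethyl-2H-chromen-6-yl)-4,4,5,5-tetramethyl-1,3,2-dioxaborolane | CC1(C)C=Cc2cc(B3OC(C)(C)C(C)(C)O3)ccc2O1 | intermediate
16 | 2-(2,2-dimethyl-3,4-dihydro-2H-chromen-6-yl)-4,4,5,5-tetramethyl-1,3,2-dioxaborolane | CC1(C)CCc2cc(B3OC(C)(C)C(C)(C)O3)ccc2O1 | intermediate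
17 | 3-(2,2-dimethyl-3,4-dihydro-2H-chromen-6-yl)-8-(3-methylbut-2-en-1-yl)-7-(triisopropylsilyloxy)-4H-chromen-4-one | CC(C)=CCc1c(O[Si](C(C)C)(C(C)C)C(C)C)ccc2c1OC=C(c1ccc3c(c1)CCC(C)(C)O3)C2=O | intermediate
18 | rac-3-(2,2-dimethyl-3,4-dihydro-2H-chromen-6-yl)-8-(3-methylbut-2-en-1-yl)-7-(triisopropylsilyloxy)-2,3-dihydro-4H-chromen-4-one | CC(C)=CCc1c(O[Si](C(C)C)(C(C)C)C(C)C)ccc2c1OCC(c1ccc3c(c1)CCC(C)(C)O3)C2=O | intermediate
19 | (3R,4R)-3-(2,2-dimethyl-3,4-dihydro-2H-chromen-6-yl)-8-(3-methylbut-2-en-1-yl)-7-(triisopropylsilyloxy)-3,4-dihydro-2H-chromen-4-ol (cis) | CC(C)=CCc1c(O[Si](C(C)C)(C(C)C)C(C)C)ccc2c1OC[C@@H](c1ccc3c(c1)CCC(C)(C)O3)[C@H]2O | intermediate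
20 | (3R)-3-(2,2-dimethyl-3,4-dihydro-2H-chromen-6-yl)-8-(3-methylbut-2-en-1-yl)-7-(triisopropylsilyloxy)-2,3-dihydro-4H-chromen-4-one | CC(C)=CCc1c(O[Si](C(C)C)(C(C)C)C(C)C)ccc2c1OC[C@@H](c1ccc3c(c1)CCC(C)(C)O3)C2=O | intermediate
21 | (3R)-3-(2,2-dimethyl-3,4-dihydro-2H-chromen-6-yl)-7-hydroxy-8-(3-methylbut-2-en-1-yl)-2,3-dihydro-4H-chromen-4-one | CC(C)=CCc1c(O)ccc2c1OC[C@@H](c1ccc3c(c1)CCC(C)(C)O3)C2=O | target

**Totals**
Total step count: 14.
Longest linear sequence: 9 steps (3 → 4 → 5 → 7 → 8 → 10 → 17 → 19 → 20 → 21; the chains 1 → 2 → 5 → … → 21 and 1 → 2 → 12 → 14 → 15 → 16 → 17 → … → 21 are equally long).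

**Steps most likely to fail, with fallbacks**

Risk at step 6. Iodine meets an ortho-prenylphenol (possible iodoetherification), and the aryl silyl ether must survive DMF-DMA. The fallback moves the iodocyclisation ahead of the Claisen shift; it sets out from 5 and comes back at 10. Compound 5 is semi-hydrogenated as in step 4 but the tert-allyl ether 6 is isolated. DMF-DMA at no more than 70 °C gives (E)-3-(dimethylamino)-1-[2-hydroxy-4-(2-methylbut-3-en-2-yloxy)phenyl]prop-2-en-1-one F4. I2 in CHCl3 closes it to 3-iodo-7-(2-methylbut-3-en-2-yloxy)-4H-chromen-4-one F5, with neither a prenyl group nor a silyl ether present when iodine is used. Claisen rearrangement of F5 (o-xylene, 135 °C; 7-allyloxychromones migrate to C8) gives 7-hydroxy-3-iodo-8-(3-methylbut-2-en-1-yl)-4H-chromen-4-one F6. Silylation with TIPSCl/imidazole then gives 10.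

Risk at step 12. The ruthenium hydride may reduce the isoflavone C=C sluggishly, or the dynamic kinetic resolution may give insufficient ee or cis selectivity. The fallback replaces reduction/reoxidation by an enantioselective protonation; it sets out from 17 and comes back at 20, bypassing 19 and step 13. Conjugate reduction of 17 with LiBH(s-Bu)3 in THF at −78 °C and trapping of the enolate with Me3SiCl gives [3-(2,2-dimethyl-3,4-dihydro-2H-chromen-6-yl)-8-(3-methylbut-2-en-1-yl)-7-(triisopropylsilyloxy)-2H-chromen-4-yl]oxy-trimethylsilane F7. Catalytic enantioselective protonation of F7 (BINOL-derived N-triflyl thiophosphoramide, phenol as the stoichiometric proton source, toluene, rt) gives 20 directly. The catalyst enantiomer would have to be chosen by a test run so that the R ketone is delivered.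

Risk at step 4. The semi-hydrogenation may over-reduce, or part of the Claisen shift may go to C5 instead of C3. The fallback uses directed ortho-metalation instead of a sigmatropic shift; it sets out from 3 and comes back at 7. Resorcinol 3 with MOMCl/i-Pr2NEt gives 1,3-bis(methoxymethoxy)benzene F1. Lithiation between the two acetal oxygens (n-BuLi, THF, 0 °C), transmetalation with CuBr·SMe2 and prenyl bromide give 1,3-bis(methoxymethoxy)-2-(3-methylbut-2-en-1-yl)benzene F2. A second ortho-lithiation (n-BuLi, TMEDA, THF, −20 °C) quenched with N-methoxy-N-methylacetamide gives 1-[2,4-bis(methoxymethoxy)-3-(3-methylbut-2-en-1-yl)phenyl]ethanone F3. Brief treatment with catalytic HCl in MeOH at rt (still an achiral stage) removes both acetals to give 7.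

**Further compounds**
F1 | step 4 | 1,3-bis(methoxymethoxy)benzene | COCOc1cccc(OCOC)c1
F2 | step 4 | 1,3-bis(methoxymethoxy)-2-(3-methylbut-2-en-1-yl)benzene | COCOc1cccc(OCOC)c1CC=C(C)C
F3 | step 4 | 1-[2,4-bis(methoxymethoxy)-3-(3-methylbut-2-en-1-yl)phenyl]ethanone | CC(=O)c1ccc(OCOC)c(CC=C(C)C)c1OCOC
F4 | step 6 | (E)-3-(dimethylamino)-1-[2-hydroxy-4-(2-methylbut-3-en-2-yloxy)phenyl]prop-2-en-1-one | CN(C)/C=C/C(=O)c1ccc(OC(C)(C)C=C)cc1O
F5 | step 6 | 3-iodo-7-(2-methylbut-3-en-2-yloxy)-4H-chromen-4-one | C=CC(C)(C)Oc1ccc2c(c1)OC=C(I)C2=O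
F6 | step 6 | 7-hydroxy-3-iodo-8-(3-methylbut-2-en-1-yl)-4H-chromen-4-one | CC(C)=CCc1c(O)ccc2c1OC=C(I)C2=O
F7 | step 12 | [3-(2,2-dimethyl-3,4-dihydro-2H-chromen-6-yl)-8-(3-methylbut-2-en-1-yl)-7-(triisopropylsilyloxy)-2H-chromen-4-yl]oxy-trimethylsilane | CC(C)=CCc1c(O[Si](C(C)C)(C(C)C)C(C)C)ccc2c1OCC(c1ccc3c(c1)CCC(C)(C)O3)=C2O[Si](C)(C)C
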